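A direct plan would fold (5E,9E)-farnesylacetone A1, in one chiral-acid-catalysed polyene cyclisation terminated by the ketone oxygen, into the bicyclic hydroxy ketone A2. It would then add the last two carbons by Horner–Wadsworth–Emmons olefination (enoate A3), reduce to the diol A4 and acetylate the primary hydroxyl. Its weakest steps would be:
(a) the ketone-terminated cyclisation, because both rings and all four stereocentres would rest on one catalytic event without precedent for this terminator, with the ee still to be upgraded by recrystallisation;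
(b) the olefination of the methyl ketone, because the C13=C14 geometry would be left to a modest E preference and the Z ester removed from late material, under a base that invites oxa-Michael closure of the C8 hydroxyl;
(c) the reduction/acetylation pair, two late steps that would add no complexity and depend on telling apart the two hydroxyls of the diol.

Plan of the new route. The retrosynthesis cuts C12–C13 first (B-alkyl Suzuki coupling with an alkenyl iodide that already holds the E olefin and the acetate). It then cuts C8–C9 (ring B, by ketyl–olefin closure of a monocyclic methyl ketone), and last C9–C10 and C5–C6 (conjugate addition/allylation on a cyclohexenone that is ring A). Ring A is present from the first step; ring B is closed alone and last, through a bond that a polyene cyclisation does not make. The enabling feature is the C8 methyl carbinol next to C9 on ring B: C8 is a latent methyl ketone and the C11 arm on C9 a latent vinyl group. The trans C5–C6/C10–C9 bonds on ring A force a chair closure that sets C8 and C9 together. No acid-triggered cascade, no olefination of a ketone and no ester or diol stage remain.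

Key step: step 4

Assumption: labdane numbering is used for atoms; enone 1 is taken as commercial; the ligand antipode in step 1 is the one that delivers the alkyl group to give the 3S adduct (sense of induction assumed by analogy with simpler cyclohexenones).

Step 1
Reactants: 1 2,4,4-trimethylcyclohex-2-en-1-one; 2 2-(2-bromoethyl)-2-methyl-1,3-dioxolane; 3 allyl iodide
Product: 5 (2R,3S)-2,4,4-trimethyl-3-[2-(2-methyl-1,3-dioxolan-2-yl)ethyl]-2-(prop-2-en-1-yl)cyclohexan-1-one, via magnesium enolate 4 (not isolated)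
Conditions: 2, Mg, THF, 23 °C (Grignard reagent); 1, CuBr·SMe2 (5 mol%), (R)-1-[(S)-2-(diphenylphosphino)ferrocenyl]ethyldicyclohexylphosphine (6 mol%), t-BuOMe, −60 °C; then 3 (3 equiv), DMPU, −60 → 0 °C
Reagents that add atoms: 2-(2-bromoethyl)-2-methyl-1,3-dioxolane (2), CC1(CCBr)OCCO1; allyl iodide (3), C=CCI
Why: Copper-catalysed asymmetric conjugate addition of the Grignard reagent to the 2-methyl enone (ligand control, sets C5 = ring C3) gives the regio-defined enolate 4, whose allylation should occur on the face opposite to the new C3 side chain, so that the quaternary C10 carries the allyl group trans to that chain (tandem conjugate addition/enolate alkylation).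

Step 2
Reactants: 5 (2R,3S)-2,4,4-trimethyl-3-[2-(2-methyl-1,3-dioxolan-2-yl)ethyl]-2-(prop-2-en-1-yl)cyclohexan-1-one
Product: 8 4-[(1S,2R)-2,6,6-trimethyl-2-(prop-2-en-1-yl)cyclohexyl]butan-2-one, via hydrazone 6 (not isolated), via dioxolane 7 (not isolated)
Conditions: N2H4·H2O, KOH, diethylene glycol, 130 → 200 °C; extractive work-up; then 1 M aq. HCl/THF, 23 °C
Reagents that add atoms: water, O
Why: Huang-Minlon Wolff–Kishner reduction should remove the ring carbonyl, which only served to make the two C–C bonds, without touching the dioxolane, the terminal olefin or either stereocentre (C10 quaternary, C5 not acidic), and aqueous acid then unmasks the methyl ketone.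

Step 3
Reactants: 8 4-[(1S,2R)-2,6,6-trimethyl-2-(prop-2-en-1-yl)cyclohexyl]butan-2-one
Product: 9 (2E)-3-[(1R,2S)-1,3,3-trimethyl-2-(3-oxobutyl)cyclohexyl]prop-2-en-1-yl acetate
Conditions: Pd(OAc)2 (10 mol%), 1,4-benzoquinone (2 equiv), AcOH/DMSO (1:1), 4 Å molecular sieves, 40 °C
Reagents that add atoms: acetic acid, CC(=O)O
Why: Linear-selective allylic C–H acetoxylation of a terminal olefin by divalent palladium (White type) should pass through a π-allyl complex formed at the only allylic CH2 (C9) and be attacked by acetate at the unhindered terminus, which moves the double bond to C9=C11 with E geometry and installs the leaving group for step 4, the ketone being inert.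

Step 4
Reactants: 9 (2E)-3-[(1R,2S)-1,3,3-trimethyl-2-(3-oxobutyl)cyclohexyl]prop-2-en-1-yl acetate
Product: 10 (1R,2R,4aS,8aS)-1-ethenyl-2,5,5,8a-tetramethyldecahydronaphthalen-2-ol
Conditions: SmI2 (2.5 equiv, 0.1 M in THF), HMPA (10 equiv), slow addition of 9, 0 → 23 °C; aq. NH4Cl
Reagents that add atoms: none
Why: SmI2/HMPA reduces the methyl ketone to a ketyl radical anion at C8, which adds 6-exo-trig to C9 of the E allylic acetate; the C11 radical is reduced by a second SmI2 to an organosamarium that expels the β-acetate at once, which makes the addition irreversible and leaves the vinyl group (C11=C12) as the handle for the side chain. The closest known reaction type is the SmI2-promoted ketyl–olefin coupling/β-elimination sequence of ketones that bear an allylic leaving group, which gives trans-2-alkenyl cycloalkanols. Ring B is closed by 6-exo-trig radical addition (C8–C9), ring A being present already. C8 and C9 are set together in a chair transition state that is trans-fused to ring A, because the C5–C6 and C10–C9 bonds are trans-diequatorial on ring A (C5 and C10 from step 1): the bulky HMPA-solvated O–Sm group takes the equatorial position away from the axial C10 methyl (8α-O, 8β-CH3, 8R), and the alkenyl arm stays equatorial and anti to the oxygen (9β, 9R). The step needs reduction of the ketone before the allylic acetate (much faster without a palladium co-catalyst) and exo over 7-endo attack, which the ring size and the polarisation of the olefin by the CH2OAc group favour.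

Step 5
Reactants: 11 but-2-yn-1-ol
Product: 13 (2E)-3-iodobut-2-en-1-ol, via alkenylzirconocene 12 (not isolated)
Conditions: Cp2Zr(H)Cl (2.3 equiv), THF, 23 °C; then I2 (1.1 equiv), 0 °C; aq. Na2S2O3
Reagents that add atoms: iodine, II
Why: Syn hydrozirconation with excess Schwartz reagent should place zirconium, after equilibration, on the alkyne carbon that bears the small methyl group, and iodinolysis with retention then gives the E alkenyl iodide, so the C13=C14 geometry is fixed here by a stereospecific syn addition.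

Step 6
Reactants: 13 (2E)-3-iodobut-2-en-1-ol; 14 acetic anhydride
Product: 15 (2E)-3-iodobut-2-en-1-yl acetate
Conditions: Ac2O (1.2 equiv), pyridine, DMAP (cat.), CH2Cl2, 0 °C
Reagents that add atoms: acetic anhydride (14), CC(=O)OC(C)=O
Why: Standard acylation of a primary allylic alcohol, which brings the acetate of the target in on the small fragment.

Step 7
Reactants: 10 (1R,2R,4aS,8aS)-1-ethenyl-2,5,5,8a-tetramethyldecahydronaphthalen-2-ol; 15 (2E)-3-iodobut-2-en-1-yl acetate
Product: 17 (2E)-5-[(1R,2R,4aS,8aS)-2-hydroxy-2,5,5,8a-tetramethyldecahydronaphthalen-1-yl]-3-methylpent-2-en-1-yl acetate (CNP0268033.1), via alkylborane 16 (not isolated)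
Conditions: 9-BBN-H (2.5 equiv), THF, 23 → 45 °C; then 15 (1.3 equiv), Pd(dppf)Cl2 (5 mol%), AsPh3 (10 mol%), Cs2CO3 (3 equiv), DMF/H2O, 23 °C
Reagents that add atoms: (2E)-3-iodobut-2-en-1-yl acetate (15), C/C(I)=C\COC(C)=O
Why: Anti-Markovnikov hydroboration of the monosubstituted vinyl group (the tertiary hydroxyl only consumes one equivalent of borane) gives 16, which should undergo B-alkyl Suzuki–Miyaura coupling with retention of the E geometry, since oxidative addition to the C–I bond is much faster than ionisation of the trisubstituted allylic acetate and the mild base at 23 °C spares the acetate and the tertiary alcohol.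

Compound list
1 | 2,4,4-trimethylcyclohex-2-en-1-one | CC1=CC(C)(C)CCC1=O | starting material
2 | 2-(2-bromoethyl)-2-methyl-1,3-dioxolane | CC1(CCBr)OCCO1 | starting material
3 | allyl iodide (3-iodoprop-1-ene) | C=CCI | starting material
4 | bromomagnesium (3S)-2,4,4-trimethyl-3-[2-(2-methyl-1,3-dioxolan-2-yl)ethyl]cyclohex-1-en-1-olate | CC1=C(O[Mg]Br)CCC(C)(C)[C@@H]1CCC2(C)OCCO2 | intermediate
5 | (2R,3S)-2,4,4-trimethyl-3-[2-(2-methyl-1,3-dioxolan-2-yl)ethyl]-2-(prop-2-en-1-yl)cyclohexan-1-one | C=CC[C@@]1(C)C(=O)CCC(C)(C)[C@@H]1CCC2(C)OCCO2 | intermediate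
6 | (2R,3S)-2,4,4-trimethyl-3-[2-(2-methyl-1,3-dioxolan-2-yl)ethyl]-2-(prop-2-en-1-yl)cyclohexan-1-one hydrazone | C=CC[C@@]1(C)C(=NN)CCC(C)(C)[C@@H]1CCC2(C)OCCO2 | intermediate
7 | 2-methyl-2-{2-[(1S,2R)-2,6,6-trimethyl-2-(prop-2-en-1-yl)cyclohexyl]ethyl}-1,3-dioxolane | C=CC[C@@]1(C)CCCC(C)(C)[C@@H]1CCC2(C)OCCO2 | intermediate
8 | 4-[(1S,2R)-2,6,6-trimethyl-2-(prop-2-en-1-yl)cyclohexyl]butan-2-one | C=CC[C@@]1(C)CCCC(C)(C)[C@@H]1CCC(C)=O | intermediate
9 | (2E)-3-[(1R,2S)-1,3,3-trimethyl-2-(3-oxobutyl)cyclohexyl]prop-2-en-1-yl acetate | CC(=O)OC/C=C/[C@@]1(C)CCCC(C)(C)[C@@H]1CCC(C)=O | intermediate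
10 | (1R,2R,4aS,8aS)-1-ethenyl-2,5,5,8a-tetramethyldecahydronaphthalen-2-ol (trans-decalin, 8α-OH, 9β-vinyl) | C=C[C@@H]1[C@@]2(C)CCCC(C)(C)[C@@H]2CC[C@@]1(C)O | intermediate
11 | but-2-yn-1-ol | CC#CCO | starting material
12 | (E)-alkenylzirconocene chloride of the zirconium alkoxide, Cp2Zr(Cl)–C(CH3)=CH–CH2–O–Zr(Cl)Cp2, zirconium on C3 trans to the CH2O group | C/C(=C\CO[Zr](Cl)(C1C=CC=C1)C1C=CC=C1)[Zr](Cl)(C1C=CC=C1)C1C=CC=C1 | intermediate
13 | (2E)-3-iodobut-2-en-1-ol | C/C(I)=C\CO | intermediate
14 | acetic anhydride | CC(=O)OC(C)=O | starting material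
15 | (2E)-3-iodobut-2-en-1-yl acetate | C/C(I)=C\COC(C)=O | intermediate
16 | 9-{2-[(1R,2R,4aS,8aS)-2-hydroxy-2,5,5,8a-tetramethyldecahydronaphthalen-1-yl]ethyl}-9-borabicyclo[3.3.1]nonane | B1(CC[C@@H]2[C@@]3(C)CCCC(C)(C)[C@@H]3CC[C@@]2(C)O)C2CCCC1CCC2 | intermediate
17 | (2E)-5-[(1R,2R,4aS,8aS)-2-hydroxy-2,5,5,8a-tetramethyldecahydronaphthalen-1-yl]-3-methylpent-2-en-1-yl acetate; (5S,8R,9R,10S,13E) | CC(=O)OC/C=C(\C)CC[C@@H]1[C@@]2(C)CCCC(C)(C)[C@@H]2CC[C@@]1(C)O | target

Total step count: 7. Longest linear sequence: 5 (steps 1, 2, 3, 4, 7).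

Steps most likely to fail

Step 4. The ketyl may be reduced on to the secondary alcohol, or close 7-endo, before it attacks the hindered C9 next to the quaternary C10; the oxygen may also end up axial. The fallback sets out from 9 and replaces the radical closure by a two-electron allylmetal addition. Pd(PPh3)4 (cat.) and InI in THF at 23 °C should convert the allylic acetate into the allylindium species acetoxy(iodo){(2E)-3-[(1R,2S)-1,3,3-trimethyl-2-(3-oxobutyl)cyclohexyl]prop-2-en-1-yl}indium F1. This can only add to the ketone through its γ-carbon (C9), in a chair, six-membered cyclic transition state with the E olefin. It comes back to the route at 10.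

Step 1. The conjugate addition to a trisubstituted enone whose β-carbon is neopentylic may be slow and poorly enantioselective. The fallback sets out from 2 and the less hindered 4,4-dimethylcyclohex-2-en-1-one F2. The same copper-catalysed addition of the Grignard reagent of 2, well precedented for this enone, gives bromomagnesium (3R)-4,4-dimethyl-3-[2-(2-methyl-1,3-dioxolan-2-yl)ethyl]cyclohex-1-en-1-olate F3. Quenching with MeI gives (2R,3R)-2,4,4-trimethyl-3-[2-(2-methyl-1,3-dioxolan-2-yl)ethyl]cyclohexan-1-one F4. Equilibrating silylation (TMSCl, NaI, Et3N, MeCN) gives the more substituted enol ether trimethyl({(3S)-2,4,4-trimethyl-3-[2-(2-methyl-1,3-dioxolan-2-yl)ethyl]cyclohex-1-en-1-yl}oxy)silane F5. MeLi then releases lithium (3S)-2,4,4-trimethyl-3-[2-(2-methyl-1,3-dioxolan-2-yl)ethyl]cyclohex-1-en-1-olate F6. Allyl iodide alkylates F6 anti to the side chain, and the route is rejoined at 5.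

Step 3. C–H cleavage at the neopentylic allylic CH2 may be too slow, so that Wacker-type oxidation or olefin migration takes over. The fallback sets out from 8 and makes the allylic oxygen by an ene-type oxidation. Isomerisation with RuHCl(CO)(PPh3)3 (toluene, 80 °C) gives 4-{(1S,2R)-2,6,6-trimethyl-2-[(1E)-prop-1-en-1-yl]cyclohexyl}butan-2-one F7. SeO2 (cat.)/t-BuOOH oxidises its only allylic C–H bonds, those of the terminal methyl, to 4-{(1S,2R)-2-[(1E)-3-hydroxyprop-1-en-1-yl]-2,6,6-trimethylcyclohexyl}butan-2-one F8. Acetylation (Ac2O, pyridine) comes back to the route at 9.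

Further compounds
F1 | step 4 | acetoxy(iodo){(2E)-3-[(1R,2S)-1,3,3-trimethyl-2-(3-oxobutyl)cyclohexyl]prop-2-en-1-yl}indium | CC(=O)O[In](I)C/C=C/[C@@]1(C)CCCC(C)(C)[C@@H]1CCC(C)=O
F2 | step 1 | 4,4-dimethylcyclohex-2-en-1-one | CC1(C)CCC(=O)C=C1
F3 | step 1 | bromomagnesium (3R)-4,4-dimethyl-3-[2-(2-methyl-1,3-dioxolan-2-yl)ethyl]cyclohex-1-en-1-olate | C1=C(O[Mg]Br)CCC(C)(C)[C@@H]1CCC2(C)OCCO2
F4 | step 1 | (2R,3R)-2,4,4-trimethyl-3-[2-(2-methyl-1,3-dioxolan-2-yl)ethyl]cyclohexan-1-one | C[C@H]1C(=O)CCC(C)(C)[C@@H]1CCC2(C)OCCO2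
F5 | step 1 | trimethyl({(3S)-2,4,4-trimethyl-3-[2-(2-methyl-1,3-dioxolan-2-yl)ethyl]cyclohex-1-en-1-yl}oxy)silane | CC1=C(O[Si](C)(C)C)CCC(C)(C)[C@@H]1CCC2(C)OCCO2
F6 | step 1 | lithium (3S)-2,4,4-trimethyl-3-[2-(2-methyl-1,3-dioxolan-2-yl)ethyl]cyclohex-1-en-1-olate | CC1=C(O[Li])CCC(C)(C)[C@@H]1CCC2(C)OCCO2
F7 | step 3 | 4-{(1S,2R)-2,6,6-trimethyl-2-[(1E)-prop-1-en-1-yl]cyclohexyl}butan-2-one | C/C=C/[C@@]1(C)CCCC(C)(C)[C@@H]1CCC(C)=O
F8 | step 3 | 4-{(1S,2R)-2-[(1E)-3-hydroxyprop-1-en-1-yl]-2,6,6-trimethylcyclohexyl}butan-2-one | OC/C=C/[C@@]1(C)CCCC(C)(C)[C@@H]1CCC(C)=O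
A1 | direct plan | (5E,9E)-6,10,14-trimethylpentadeca-5,9,13-trien-2-one ((E,E)-farnesylacetone) | CC(=O)CC/C=C(\C)CC/C=C(\C)CCC=C(C)C
A2 | direct plan | 4-[(1R,2R,4aS,8aS)-2-hydroxy-2,5,5,8a-tetramethyldecahydronaphthalen-1-yl]butan-2-one | CC(=O)CC[C@@H]1[C@@]2(C)CCCC(C)(C)[C@@H]2CC[C@@]1(C)O
A3 | direct plan | ethyl (2E)-5-[(1R,2R,4aS,8aS)-2-hydroxy-2,5,5,8a-tetramethyldecahydronaphthalen-1-yl]-3-methylpent-2-enoate | CCOC(=O)/C=C(\C)CC[C@@H]1[C@@]2(C)CCCC(C)(C)[C@@H]2CC[C@@]1(C)O
A4 | direct plan | (1R,2R,4aS,8aS)-1-[(3E)-5-hydroxy-3-methylpent-3-en-1-yl]-2,5,5,8a-tetramethyldecahydronaphthalen-2-ol | OC/C=C(\C)CC[C@@H]1[C@@]2(C)CCCC(C)(C)[C@@H]2CC[C@@]1(C)O
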